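**Direct plan and its weak points**

A direct plan would take rings B and C from orsellinic acid (A1), tell their phenols apart with benzyl, allyl and methyl groups, and join the two units through a mixed anhydride to the ring B–ring C didepside phenol A2.
A2 would be esterified with the diazoketo acid A3 to diazoketone A4. Ring A would be built last, by photochemical Wolff rearrangement of A4 and benzannulation of the vinylketene with (triisopropylsilyloxy)acetylene (A5), then desilylation and hydrogenolysis.
Weakest points:
- The protecting-group stretch from A1 to A2 (benzylations, allylations, a methylation, a saponification, two deallylations) would take about eight operations and form one skeletal bond.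
- The photochemical benzannulation would come late, on a vinylketene whose terminus bears an electron-poor aryl ester, a substrate class on which it is untested. Photoisomerisation of the enone, closure of the ketene onto the ester and acylation of the product phenol could each drain advanced material.
- The run-up to the small, sensitive partners A3 and A5 (about five steps, with a diazo transfer, a cold saponification of a diazo ester and a volatile silyl ynol ether) would only supply six carbons of one orsellinate ring.

**Retrosynthetic overview**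

Each orsellinoyl ring is cut at two bonds at once: its depside bond C(=O)–O (ring B carbonyl to O4 of ring C; ring A carbonyl to O4′ of ring B) and its ring bond C1–C6 between the carboxyl-bearing and the methyl-bearing carbon.
This unravels ring B and ring A into the same open-chain tetraketide, acylketene 9, released by heat from diketo-dioxinone 8 (two steps from 2,2,6-trimethyl-4H-1,3-dioxin-4-one).
The rings form in the order C, B, A, each by the C2-to-C7 aldol closure of a tetraketide chain as in the biosynthesis: ring C from 4-methoxy-6-methyl-2H-pyran-2-one, whose enol ether becomes the C2 methoxy group; ring B by capture of 9 at O4 of phenol 5; ring A by a second capture at O4′.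
The hydroxyls at C2′, C2″ and C4″ are formed free and O4′ is the most reactive oxygen when it is needed, so no phenol is protected (one benzyl ester is the only protecting group), and no diazo compound, ynol ether or late photochemical step is used.

Key step: step 5

Remark: the target has no stereocentre. Ring A is the terminal 2,4-dihydroxy-6-methylbenzoyl unit (atoms double-primed), ring B the central unit (primed), ring C the 2-methoxy-6-methylbenzoic acid unit (unprimed). Tetraketide chain atoms are numbered from the acyl carbon (C1) to the methyl carbon (C8). Compounds 1 and 6, N-methoxy-N-methylacetamide and 1.0 M NaOCH2Ph in benzyl alcohol are taken as commercial. The acylketene released on heating 8 is the same short-lived species in steps 5 and 6; it is numbered 9 and entered once, at step 5, where it first forms.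

**Route**

Step 1
Reactants: 1 4-methoxy-6-methyl-2H-pyran-2-one
Product: 2 4-methoxy-6-(2-oxopropyl)-2H-pyran-2-one
Conditions: LiN(i-Pr)2 (1.1 equiv), THF, −78 °C; then MeC(O)N(OMe)Me (1.2 equiv), −78 to 0 °C; aq. HCl
Reagents that add atoms: N-methoxy-N-methylacetamide, CC(=O)N(C)OC
Why: Deprotonation of the C6 methyl group gives the vinylogous ester anion, which is C-acylated at the exocyclic carbon by the N-methoxy-N-methyl amide (Claisen-type acylation); the chelated tetrahedral adduct persists until the acidic quench, so the more acidic product cannot quench unreacted anion and no second addition occurs.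

Step 2
Reactants: 2 4-methoxy-6-(2-oxopropyl)-2H-pyran-2-one
Product: 5 benzyl 4-hydroxy-2-methoxy-6-methylbenzoate, via open-chain ester 3 (not isolated), via aldol adduct 4 (not isolated)
Conditions: NaOCH2Ph (1.0 M in PhCH2OH, 3 equiv), THF, 0 to 45 °C; then aq. HCl to pH 3
Reagents that add atoms: sodium benzyloxide, [Na+].[O-]Cc1ccccc1
Why: Benzyloxide opens the lactone at its carbonyl carbon to the benzyl 3-methoxy-5,7-dioxooct-2-enoate 3 (ring-opening transesterification), whose dienolate adds through the ester α-carbon C2 to the C7 ketone (intramolecular aldol, six-membered ring) to give 4, and loss of water with enolisation aromatises ring C with the methoxy group already at C2 and the hydroxyl free at C4 (biogenetic-type polyketide cyclisation; a sodium counter-ion favours the aldol over the Claisen mode of closure).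

Step 3
Reactants: 6 2,2,6-trimethyl-4H-1,3-dioxin-4-one
Product: 7 2,2-dimethyl-6-(2-oxopropyl)-4H-1,3-dioxin-4-one
Conditions: 6 (2.0 equiv), LiN(SiMe3)2 (2.0 equiv), THF, −78 °C; then AcCl (1.0 equiv), −78 to −20 °C; aq. HCl
Reagents that add atoms: acetyl chloride, CC(Cl)=O
Why: γ-Deprotonation of the dioxinone methyl group gives the lithium dienolate, which is C-acylated by acetyl chloride (crossed Claisen-type acylation); half of the enolate serves as base for the more acidic product, and the unreacted 6 is recovered.

Step 4
Reactants: 7 2,2-dimethyl-6-(2-oxopropyl)-4H-1,3-dioxin-4-one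
Product: 8 6-(2,4-dioxopentyl)-2,2-dimethyl-4H-1,3-dioxin-4-one
Conditions: LiN(i-Pr)2 (2.2 equiv), THF, −78 °C; then MeC(O)N(OMe)Me (1.1 equiv), −78 to −30 °C; aq. HCl to pH 3 at 0 °C; used without storage
Reagents that add atoms: N-methoxy-N-methylacetamide, CC(=O)N(C)OC
Why: Two equivalents of amide base give the dianion of the β-keto dioxinone, which reacts at its terminal carbon with the N-methoxy-N-methyl amide (dianion Claisen acylation), the chelated adduct preventing over-addition.

Step 5
Reactants: 5 benzyl 4-hydroxy-2-methoxy-6-methylbenzoate, 8 6-(2,4-dioxopentyl)-2,2-dimethyl-4H-1,3-dioxin-4-one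
Product: 12 benzyl 4-[(2,4-dihydroxy-6-methylbenzoyl)oxy]-2-methoxy-6-methylbenzoate, via acylketene 9 (not isolated), via triketo ester 10 (not isolated), via aldol adduct 11 (not isolated)
Conditions: 5 (1.0 equiv), toluene, 110 °C, 8 (1.2 equiv) added over 1 h under a N2 stream; concentrate; then Et3N (2 equiv), CH2Cl2, 0 °C to rt; aq. HCl wash
Reagents that add atoms: none
Why: Heating 8 causes a retro-hetero-Diels–Alder cycloreversion that expels acetone and releases acylketene 9, which the single hydroxyl of 5 (O4 of ring C) captures to give the aryl 3,5,7-trioxooctanoate 10, so that the ring B–ring C depside bond C(=O)–O4 is made without any activating agent. Triethylamine then enolises the β-keto ester, C2 of the chain adds to the C7 ketone (6-(enolendo)-exo-trig aldol, forming the C1′–C6′ bond of ring B) to give 11, and loss of water with enolisation of the two remaining ketones aromatises ring B. The closest known reaction type is the resorcylate synthesis by thermolysis of a diketo-dioxinone in the presence of an alcohol or phenol followed by aldol aromatisation. No stereocentre is created, since the two stereocentres of 11 are transient and vanish on aromatisation. The selectivity needed is C-cyclisation (C2 to C7) over closure of the ketene or of 10 through the C5 enol oxygen and over loss of the aryloxide; it should be secured by keeping 5 in excess over the short-lived ketene through slow addition of 8, by a short heating time, and by a mild amine base in an aprotic solvent, under which C2 is the only carbon that reaches a ketone through a six-membered transition state. The hydroxyls at C2′ and C4′ emerge free, so ring B needs no protecting group and O4′ is ready for the next capture.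

Step 6
Reactants: 12 benzyl 4-[(2,4-dihydroxy-6-methylbenzoyl)oxy]-2-methoxy-6-methylbenzoate, 8 6-(2,4-dioxopentyl)-2,2-dimethyl-4H-1,3-dioxin-4-one
Product: 15 benzyl 4-{[4-[(2,4-dihydroxy-6-methylbenzoyl)oxy]-2-hydroxy-6-methylbenzoyl]oxy}-2-methoxy-6-methylbenzoate, via triketo ester 13 (not isolated), via aldol adduct 14 (not isolated)
Conditions: 12 (1.0 equiv), toluene, 110 °C, 8 (1.1 equiv) added over 1 h under a N2 stream; concentrate; then Et3N (2 equiv), CH2Cl2, 0 °C to rt; aq. HCl wash
Reagents that add atoms: none
Why: The ketene capture and aldol aromatisation of step 5 are repeated with a second portion of 8: the unhindered, non-chelated hydroxyl at C4′ of ring B should trap the acylketene (the short-lived species 9 of step 5, released afresh on heating 8) in preference to the hydrogen-bonded hydroxyl at C2′, and triketo ester 13 then closes from C2 to C7 (6-(enolendo)-exo-trig aldol) to 14 and aromatises to ring A with both of its hydroxyls free, while the mild amine base leaves the two depside esters and the benzyl ester intact.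

Step 7
Reactants: 15 benzyl 4-{[4-[(2,4-dihydroxy-6-methylbenzoyl)oxy]-2-hydroxy-6-methylbenzoyl]oxy}-2-methoxy-6-methylbenzoate
Product: 16 4-{[4-[(2,4-dihydroxy-6-methylbenzoyl)oxy]-2-hydroxy-6-methylbenzoyl]oxy}-2-methoxy-6-methylbenzoic acid (CNP0283563.0)
Conditions: H2 (1 atm), Pd/C (10% palladium on carbon), EtOAc/THF, rt
Reagents that add atoms: none
Why: Hydrogenolysis of the benzyl ester over palladium releases the carboxylic acid of ring C, while the aryl esters, the methyl ether and the free phenols are inert under these neutral conditions.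

**Compound list**

1 | 4-methoxy-6-methyl-2H-pyran-2-one | COC1=CC(=O)OC(C)=C1 | starting material
2 | 4-methoxy-6-(2-oxopropyl)-2H-pyran-2-one | COC1=CC(=O)OC(CC(C)=O)=C1 | intermediate
3 | benzyl (2E)-3-methoxy-5,7-dioxooct-2-enoate (open-chain ester, not isolated) | CC(=O)CC(=O)C/C(OC)=C\C(=O)OCc1ccccc1 | intermediate
4 | benzyl 6-hydroxy-2-methoxy-6-methyl-4-oxocyclohex-2-ene-1-carboxylate (aldol adduct, mixture of stereoisomers, not isolated) | COC1=CC(=O)CC(C)(O)C1C(=O)OCc1ccccc1 | intermediate
5 | benzyl 4-hydroxy-2-methoxy-6-methylbenzoate (ring C phenol) | COc1cc(O)cc(C)c1C(=O)OCc1ccccc1 | intermediate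
6 | 2,2,6-trimethyl-4H-1,3-dioxin-4-one | CC1=CC(=O)OC(C)(C)O1 | starting material
7 | 2,2-dimethyl-6-(2-oxopropyl)-4H-1,3-dioxin-4-one | CC(=O)CC1=CC(=O)OC(C)(C)O1 | intermediate
8 | 6-(2,4-dioxopentyl)-2,2-dimethyl-4H-1,3-dioxin-4-one (diketo-dioxinone) | CC(=O)CC(=O)CC1=CC(=O)OC(C)(C)O1 | intermediate
9 | 3,5,7-trioxooct-1-en-1-one (acylketene, not isolated) | O=C=CC(=O)CC(=O)CC(C)=O | intermediate
10 | benzyl 2-methoxy-6-methyl-4-[(3,5,7-trioxooctanoyl)oxy]benzoate (triketo ester, not isolated) | CC(=O)CC(=O)CC(=O)CC(=O)Oc1cc(C)c(C(=O)OCc2ccccc2)c(OC)c1 | intermediate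
11 | benzyl 4-{[(2-hydroxy-2-methyl-4,6-dioxocyclohexyl)carbonyl]oxy}-2-methoxy-6-methylbenzoate (aldol adduct, mixture of stereoisomers, not isolated) | CC1(O)CC(=O)CC(=O)C1C(=O)Oc1cc(C)c(C(=O)OCc2ccccc2)c(OC)c1 | intermediate
12 | benzyl 4-[(2,4-dihydroxy-6-methylbenzoyl)oxy]-2-methoxy-6-methylbenzoate (ring B–ring C didepside) | Cc1cc(O)cc(O)c1C(=O)Oc1cc(C)c(C(=O)OCc2ccccc2)c(OC)c1 | intermediate
13 | benzyl 4-({2-hydroxy-6-methyl-4-[(3,5,7-trioxooctanoyl)oxy]benzoyl}oxy)-2-methoxy-6-methylbenzoate (triketo ester, not isolated) | CC(=O)CC(=O)CC(=O)CC(=O)Oc1cc(C)c(C(=O)Oc2cc(C)c(C(=O)OCc3ccccc3)c(OC)c2)c(O)c1 | intermediate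
14 | benzyl 4-{[2-hydroxy-4-{[(2-hydroxy-2-methyl-4,6-dioxocyclohexyl)carbonyl]oxy}-6-methylbenzoyl]oxy}-2-methoxy-6-methylbenzoate (aldol adduct, mixture of stereoisomers, not isolated) | CC1(O)CC(=O)CC(=O)C1C(=O)Oc1cc(C)c(C(=O)Oc2cc(C)c(C(=O)OCc3ccccc3)c(OC)c2)c(O)c1 | intermediate
15 | benzyl 4-{[4-[(2,4-dihydroxy-6-methylbenzoyl)oxy]-2-hydroxy-6-methylbenzoyl]oxy}-2-methoxy-6-methylbenzoate | Cc1cc(O)cc(O)c1C(=O)Oc1cc(C)c(C(=O)Oc2cc(C)c(C(=O)OCc3ccccc3)c(OC)c2)c(O)c1 | intermediate
16 | 4-{[4-[(2,4-dihydroxy-6-methylbenzoyl)oxy]-2-hydroxy-6-methylbenzoyl]oxy}-2-methoxy-6-methylbenzoic acid (CNP0283563.0) | COc1cc(OC(=O)c2c(C)cc(OC(=O)c3c(C)cc(O)cc3O)cc2O)cc(C)c1C(=O)O | target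

**Step count and risk**

Total: 7 steps. Longest linear sequence: 5 steps (steps 1, 2, 5, 6, 7 or steps 3, 4, 5, 6, 7).

Steps most likely to fail:

1. Step 5 (first ketene capture and aromatisation).
   - Risk: the capture of the ketene by the phenol can reverse at 110 °C, and the ketene, or the enolate of 10 after loss of the aryloxide, can close irreversibly through its own C5 enol oxygen, which consumes the tetraketide. Cleavage of the aryl ester during the base stage is a second risk.
   - Fallback: it sets out from 5 and comes back at 12. Commercial orsellinic acid (A1) would be allylated on all three oxygens (allyl bromide, K2CO3, DMF, 60 °C) to allyl 2,4-bis(allyloxy)-6-methylbenzoate F1 and saponified (KOH, MeOH/H2O/1,4-dioxane, reflux; then aq. HCl) to 2,4-bis(allyloxy)-6-methylbenzoic acid F2. F2 and 5 would be joined through the mixed trifluoroacetic anhydride ((CF3CO)2O, toluene, rt) to benzyl 4-{[2,4-bis(allyloxy)-6-methylbenzoyl]oxy}-2-methoxy-6-methylbenzoate F3. Both allyl ethers would then be removed (Pd(PPh3)4 cat., morpholine, THF, rt) to give 12.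

2. Step 6 (second ketene capture and aromatisation).
   - Risk: besides the reversal and lactonisation named for step 5, site selectivity between the two hydroxyls of ring B could be poor (double capture), and the existing depside ester could be cleaved or could migrate during the base stage.
   - Fallback: it sets out from 12 and comes back at 15. 12 would be acylated at the non-chelated O4′ with acid F2 (prepared from A1 as in the fallback for step 5) through the mixed trifluoroacetic anhydride ((CF3CO)2O, toluene, rt) to benzyl 4-{[4-{[2,4-bis(allyloxy)-6-methylbenzoyl]oxy}-2-hydroxy-6-methylbenzoyl]oxy}-2-methoxy-6-methylbenzoate F4. Deallylation (Pd(PPh3)4 cat., morpholine, THF, rt) would give 15.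

3. Step 2 (pyranone opening and aldol aromatisation).
   - Risk: benzyloxide could add at the enol ether carbon and exchange the methoxy group, the chain could close in the Claisen sense (C-acylation by the ester) instead of the aldol sense, or the deprotonated side chain could keep the lactone from opening.
   - Fallback: it replaces steps 1 and 2; it sets out from commercial orsellinic acid (A1), not from a numbered compound, and comes back at 5. The carboxylate of A1 would be benzylated (BnBr, KHCO3, DMF, 40 °C) to benzyl 2,4-dihydroxy-6-methylbenzoate F5. The non-chelated hydroxyl would be allylated (allyl bromide, K2CO3, acetone, reflux) to benzyl 4-(allyloxy)-2-hydroxy-6-methylbenzoate F6. The chelated hydroxyl would be methylated (MeI, K2CO3, DMF, 50 °C) to benzyl 4-(allyloxy)-2-methoxy-6-methylbenzoate F7, and the allyl ether removed (Pd(PPh3)4 cat., morpholine, THF, rt) to give 5.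

**Further compounds**

F1 | step 5 | allyl 2,4-bis(allyloxy)-6-methylbenzoate | C=CCOC(=O)c1c(C)cc(OCC=C)cc1OCC=C
F2 | step 5 | 2,4-bis(allyloxy)-6-methylbenzoic acid | C=CCOc1cc(C)c(C(=O)O)c(OCC=C)c1
F3 | step 5 | benzyl 4-{[2,4-bis(allyloxy)-6-methylbenzoyl]oxy}-2-methoxy-6-methylbenzoate | C=CCOc1cc(C)c(C(=O)Oc2cc(C)c(C(=O)OCc3ccccc3)c(OC)c2)c(OCC=C)c1
F4 | step 6 | benzyl 4-{[4-{[2,4-bis(allyloxy)-6-methylbenzoyl]oxy}-2-hydroxy-6-methylbenzoyl]oxy}-2-methoxy-6-methylbenzoate | C=CCOc1cc(C)c(C(=O)Oc2cc(C)c(C(=O)Oc3cc(C)c(C(=O)OCc4ccccc4)c(OC)c3)c(O)c2)c(OCC=C)c1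
F5 | step 2 | benzyl 2,4-dihydroxy-6-methylbenzoate | Cc1cc(O)cc(O)c1C(=O)OCc1ccccc1
F6 | step 2 | benzyl 4-(allyloxy)-2-hydroxy-6-methylbenzoate | C=CCOc1cc(C)c(C(=O)OCc2ccccc2)c(O)c1
F7 | step 2 | benzyl 4-(allyloxy)-2-methoxy-6-methylbenzoate | C=CCOc1cc(C)c(C(=O)OCc2ccccc2)c(OC)c1
A1 | direct plan | orsellinic acid (2,4-dihydroxy-6-methylbenzoic acid) | Cc1cc(O)cc(O)c1C(=O)O
A2 | direct plan | benzyl 4-{[2-(benzyloxy)-4-hydroxy-6-methylbenzoyl]oxy}-2-methoxy-6-methylbenzoate | Oc1cc(C)c(C(=O)Oc2cc(C)c(C(=O)OCc3ccccc3)c(OC)c2)c(OCc2ccccc2)c1
A3 | direct plan | (2E)-5-diazo-3-methyl-4-oxopent-2-enoic acid | [N-]=[N+]=CC(=O)/C(C)=C/C(=O)O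
A4 | direct plan | 3-(benzyloxy)-4-{[4-(benzyloxycarbonyl)-3-methoxy-5-methylphenoxy]carbonyl}-5-methylphenyl (2E)-5-diazo-3-methyl-4-oxopent-2-enoate | [N-]=[N+]=CC(=O)/C(C)=C/C(=O)Oc1cc(C)c(C(=O)Oc2cc(C)c(C(=O)OCc3ccccc3)c(OC)c2)c(OCc2ccccc2)c1
A5 | direct plan | (triisopropylsilyloxy)acetylene | C#CO[Si](C(C)C)(C(C)C)C(C)C
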